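The δ-lactone ring (O1′–C2′(=O)–C3′ spiro–C4′–C5′–C6′) is opened at its alkyl C–O bond O1′–C6′. C6′ lies α to the isobutyryl ketone, so it can be brominated selectively through the kinetic enolate, is a strongly activated SN2 carbon, and keeps an adjustable configuration. The precursor is an open-chain α-bromo ketone whose C3′ carboxyl group is masked as a 2-(trimethylsilyl)ethyl ester; fluoride liberates the keto carboxylate, which closes the six-membered ring at C6′ in the same flask. Both C6′ epimers then converge on the target by kinetic protonation of one enol ether. The cyclopentanone–γ-lactone core derives from (R)-α-terpineol.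

Key step: step 9

Remark: (R)-(+)-α-terpineol is assumed to be available in high enantiomeric purity; every other stereocentre is derived from it or set by a catalyst.
Locants: the bicyclic core is numbered as cyclopenta[c]furan (C1 lactone carbonyl, O2, C3 gem-dimethyl carbon, C3a, C4, C5, C6 ketone, C6a). The δ-lactone is numbered O1′, C2′ (carbonyl), C3′ (spiro atom, identical with C5), C4′, C5′ (isopropenyl), C6′ (isobutyryl).

Step 1
Reactants: 1 (R)-(+)-α-terpineol
Product: 3 (4R)-5,5-dimethyl-4-(3-oxobutyl)oxolan-2-one, via hydroxy keto acid 2 (not isolated)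
Conditions: RuCl3 hydrate (2 mol %), NaIO4 (4 equiv), EtOAc/MeCN/H2O, 0 °C → rt; then 1 M HCl, rt
Reagents that add atoms: sodium periodate [Na+].[O-]I(=O)(=O)=O
Why: RuO4-catalysed oxidative cleavage of the trisubstituted ring alkene should give a methyl ketone and a carboxylic acid, and the tertiary alcohol then closes the γ-lactone on acidification; the terpene stereocentre (future C3a) is not touched.

Step 2
Reactants: 3 (4R)-5,5-dimethyl-4-(3-oxobutyl)oxolan-2-one
Product: 5 methyl 3-[(3R)-2,2-dimethyl-5-oxooxolan-3-yl]propanoate, via homoterpenylic acid 4 (not isolated)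
Conditions: Br2, NaOH, H2O/dioxane, 0 °C; HCl to pH 1; then MeOH, H2SO4 (cat.), 40 °C
Reagents that add atoms: methanol CO; sodium hydroxide [Na+].[OH-] (hydroxyl oxygen of acid 4 only)
Why: haloform degradation of the methyl ketone to the acid (the lactone reopens in base and recloses on acidification) followed by Fischer esterification, which the gem-dimethyl γ-lactone should survive; no stereocentre is affected.

Step 3
Reactants: 5 methyl 3-[(3R)-2,2-dimethyl-5-oxooxolan-3-yl]propanoate
Product: 7 (3aR,6aR)-3,3,6a-trimethyltetrahydro-1H-cyclopenta[c]furan-1,6(6aH)-dione, via lithium keto lactone enolate 6 (not isolated)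
Conditions: LiN(SiMe3)2 (1.05 equiv), THF, −78 → 0 °C; then MeI, DMPU, 0 °C → rt
Reagents that add atoms: iodomethane CI
Why: Dieckmann condensation of the more acidic lactone α-CH2 onto the ester (5-exo-trig, driven by the 1,3-dicarbonyl enolate) and C-methylation of that enolate; C6a can only be set cis to C3a because a trans-fused bicyclo[3.3.0] system is too strained.

Step 4
Reactants: 7 (3aR,6aR)-3,3,6a-trimethyltetrahydro-1H-cyclopenta[c]furan-1,6(6aH)-dione
Product: 8 (3aR,6aR)-5-allyl-3,3,6a-trimethyltetrahydro-1H-cyclopenta[c]furan-1,6(6aH)-dione (C5 epimers)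
Conditions: LiN(SiMe3)2 (1.05 equiv), THF, −78 °C; allyl bromide, −78 → 0 °C
Reagents that add atoms: allyl bromide C=CCBr
Why: enolate alkylation at C5, the only enolisable carbon of 7; the C5 configuration is irrelevant because C5 is made planar again in step 5.

Step 5
Reactants: 8 (3aR,6aR)-5-allyl-3,3,6a-trimethyltetrahydro-1H-cyclopenta[c]furan-1,6(6aH)-dione
Product: 10 2-(trimethylsilyl)ethyl (3aR,5R,6aR)-5-allyl-3,3,6a-trimethyl-1,6-dioxohexahydro-1H-cyclopenta[c]furan-5-carboxylate, via β-keto acid 9 (not isolated)
Conditions: LiN(iPr)2 (1.1 equiv), THF, −78 °C; CO2 gas, −78 °C; cold 1 M HCl, extraction; then Me3SiCH2CH2OH, EDC·HCl, DMAP (cat.), CH2Cl2, 0 °C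
Reagents that add atoms: carbon dioxide O=C=O; 2-(trimethylsilyl)ethanol C[Si](C)(C)CCO
Why: C-carboxylation of the tetrasubstituted enolate followed by carbodiimide (Steglich) esterification; CO2 should enter from the convex face, opposite the lactone bridge and its C3 methyl groups, which sets the quaternary C5 (future spiro C3′) with the carboxyl group cis to the 6a-methyl group and allyl on the lactone side.

Step 6
Reactants: 10 2-(trimethylsilyl)ethyl (3aR,5R,6aR)-5-allyl-3,3,6a-trimethyl-1,6-dioxohexahydro-1H-cyclopenta[c]furan-5-carboxylate; 11 4-methylpent-1-en-3-one (isopropyl vinyl ketone)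
Product: 12 2-(trimethylsilyl)ethyl (3aR,5R,6aR)-3,3,6a-trimethyl-5-[(2E)-5-methyl-4-oxohex-2-en-1-yl]-1,6-dioxohexahydro-1H-cyclopenta[c]furan-5-carboxylate
Conditions: second-generation Hoveyda–Grubbs catalyst RuCl2(H2IMes)(=CH-C6H4-2-OiPr) (5 mol %), 11 (3 equiv), CH2Cl2, 40 °C
Reagents that add atoms: none
Why: olefin cross-metathesis of the only alkene of 10 with an electron-poor vinyl ketone that does not homodimerise readily, which should give the E-enone; no stereocentre is formed.

Step 7
Reactants: 12 the (E)-enone of step 6; 13 4,4,5,5-tetramethyl-2-(prop-1-en-2-yl)-1,3,2-dioxaborolane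
Product: 14 2-(trimethylsilyl)ethyl (3aR,5R,6aR)-3,3,6a-trimethyl-5-[(2R)-5-methyl-4-oxo-2-(prop-1-en-2-yl)hexyl]-1,6-dioxohexahydro-1H-cyclopenta[c]furan-5-carboxylate
Conditions: [Rh(cod)OH]2 (2.5 mol %), (S)-BINAP (6 mol %), 13 (3 equiv), dioxane/H2O 10:1, 50 °C
Reagents that add atoms: none
Why: Rh-catalysed asymmetric 1,4-addition of an alkenylboron reagent (Hayashi–Miyaura reaction) under base-free conditions that spare the non-enolisable 1,3-dicarbonyl arrays; the chiral ligand sets C5′ by delivering isopropenyl to the Re face of the β-carbon, the sense expected for (S)-BINAP with E-enones (the antipodal ligand would be used if the sense proved opposite).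

Step 8
Reactants: 14 the keto ester of step 7
Product: 16 α-bromo ketone: 14 with one hydrogen of the side-chain CH2 between C5′ and the ketone replaced by bromine (future C6′; both epimers), via trimethylsilyl enol ether 15 (not isolated)
Conditions: LiN(SiMe3)2 (1.2 equiv), Me3SiCl (2 equiv), THF, −78 °C; then N-bromosuccinimide (1.05 equiv), −78 °C
Reagents that add atoms: N-bromosuccinimide O=C1CCC(=O)N1Br; chlorotrimethylsilane C[Si](C)(C)Cl (silyl group of 15 only)
Why: kinetic deprotonation with internal silyl quench should take the CH2 rather than the isopropyl CH (the only two enolisable sites in 14), and bromination of the electron-rich silyl enol ether at −78 °C should outrun any reaction at the isopropenyl group; no stereocontrol is needed at the new C–Br centre.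

Step 9
Reactants: 16 the α-bromo ketone of step 8
Product: 18 δ-lactone as a mixture of C6′ epimers (6′-epimer of the target expected to predominate), via tetrabutylammonium carboxylate 17 (not isolated)
Conditions: Bu4NF (1.1 equiv), THF, 0 °C → rt; pH 7 buffer
Reagents that add atoms: none
Why: Fluoride attacks silicon of the 2-(trimethylsilyl)ethyl ester and the fragment collapses to ethene, Me3SiF and the tetrabutylammonium β-keto carboxylate 17, whose oxygen displaces bromide at C6′ in an intramolecular SN2 reaction that forms the O1′–C6′ bond. The closest known reaction types are the fluoride unmasking of 2-(trimethylsilyl)ethyl esters and the O-alkylation of carboxylates by α-halo ketones (phenacyl ester formation), here in its intramolecular, lactone-forming version. The δ-lactone closes in the 6-exo-tet mode. C6′ is formed with inversion from whichever bromide epimer reacts, but the bromide epimers interconvert and C6′–H of the product is labile, so its configuration is deliberately not relied on here and is set in step 10; C3′ and C5′ are untouched. The step needs O–C bond formation at C6′ without loss of CO2, elimination of HBr or attack on the alkene: the carboxylate appears only after the electrophile is in place and with no electrophilic halogen present (so the isopropenyl group cannot halolactonise), C6′ is the only sp3 electrophile and is activated by the adjacent carbonyl, and the quaternary carboxylate salt should not decarboxylate at or below room temperature.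

Step 10
Reactants: 18 δ-lactone as a mixture of C6′ epimers
Product: 20 target CNP0216954.2, via lactone silyl enol ether 19 (not isolated)
Conditions: Me3SiOTf (1.5 equiv), Et3N (2 equiv), CH2Cl2, 0 °C; evaporation; then Bu4NF, AcOH (3 equiv), THF, −78 °C
Reagents that add atoms: none
Why: soft enolisation toward the more acidic, oxygen-bearing C6′–H should turn both epimers into one exocyclic silyl enol ether, and kinetic protonation on fluoride-induced desilylation should deliver hydrogen to C6′ from the face opposite the C5′ isopropenyl group (held out of the enol plane by 1,3-allylic strain), which places isobutyryl cis to isopropenyl as in the target.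

Compound list
1 | (R)-(+)-α-terpineol, 2-[(1R)-4-methylcyclohex-3-en-1-yl]propan-2-ol | CC1=CC[C@@H](CC1)C(C)(C)O | starting material
2 | (3R)-3-(2-hydroxypropan-2-yl)-6-oxoheptanoic acid | CC(=O)CC[C@H](CC(=O)O)C(C)(C)O | intermediate (not isolated)
3 | (4R)-5,5-dimethyl-4-(3-oxobutyl)oxolan-2-one (homoterpenyl methyl ketone) | CC(=O)CC[C@@H]1CC(=O)OC1(C)C | intermediate
4 | 3-[(3R)-2,2-dimethyl-5-oxooxolan-3-yl]propanoic acid (homoterpenylic acid) | OC(=O)CC[C@@H]1CC(=O)OC1(C)C | intermediate (not isolated)
5 | methyl 3-[(3R)-2,2-dimethyl-5-oxooxolan-3-yl]propanoate | COC(=O)CC[C@@H]1CC(=O)OC1(C)C | intermediate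
6 | lithium enolate of (3aR)-3,3-dimethyltetrahydro-1H-cyclopenta[c]furan-1,6(6aH)-dione (enolate across C6–C6a) | [Li+].[O-]C1=C2[C@@H](CC1)C(C)(C)OC2=O | intermediate (not isolated)
7 | (3aR,6aR)-3,3,6a-trimethyltetrahydro-1H-cyclopenta[c]furan-1,6(6aH)-dione, cis-fused, 6a-methyl and 3a-H on the same face | O=C1CC[C@H]2C(C)(C)OC(=O)[C@@]12C | intermediate
8 | (3aR,6aR)-5-allyl-3,3,6a-trimethyltetrahydro-1H-cyclopenta[c]furan-1,6(6aH)-dione, C5 epimers | C=CCC1C[C@H]2C(C)(C)OC(=O)[C@@]2(C)C1=O | intermediate
9 | (3aR,5R,6aR)-5-allyl-3,3,6a-trimethyl-1,6-dioxohexahydro-1H-cyclopenta[c]furan-5-carboxylic acid, carboxyl cis to the 6a-methyl group | C=CC[C@]1(C[C@H]2C(C)(C)OC(=O)[C@@]2(C)C1=O)C(=O)O | intermediate (not isolated)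
10 | 2-(trimethylsilyl)ethyl (3aR,5R,6aR)-5-allyl-3,3,6a-trimethyl-1,6-dioxohexahydro-1H-cyclopenta[c]furan-5-carboxylate | C=CC[C@]1(C[C@H]2C(C)(C)OC(=O)[C@@]2(C)C1=O)C(=O)OCC[Si](C)(C)C | intermediate
11 | 4-methylpent-1-en-3-one (isopropyl vinyl ketone) | C=CC(=O)C(C)C | starting material
12 | 2-(trimethylsilyl)ethyl (3aR,5R,6aR)-3,3,6a-trimethyl-5-[(2E)-5-methyl-4-oxohex-2-en-1-yl]-1,6-dioxohexahydro-1H-cyclopenta[c]furan-5-carboxylate | CC(C)C(=O)/C=C/C[C@]1(C[C@H]2C(C)(C)OC(=O)[C@@]2(C)C1=O)C(=O)OCC[Si](C)(C)C | intermediate
13 | 4,4,5,5-tetramethyl-2-(prop-1-en-2-yl)-1,3,2-dioxaborolane (isopropenylboronic acid pinacol ester) | C=C(C)B1OC(C)(C)C(C)(C)O1 | starting material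
14 | 2-(trimethylsilyl)ethyl (3aR,5R,6aR)-3,3,6a-trimethyl-5-[(2R)-5-methyl-4-oxo-2-(prop-1-en-2-yl)hexyl]-1,6-dioxohexahydro-1H-cyclopenta[c]furan-5-carboxylate | C=C(C)[C@@H](CC(=O)C(C)C)C[C@]1(C[C@H]2C(C)(C)OC(=O)[C@@]2(C)C1=O)C(=O)OCC[Si](C)(C)C | intermediate
15 | trimethylsilyl enol ether of 14 (side-chain ketone enolised toward the future C6′, alkene geometry not defined) | C=C(C)[C@@H](C=C(O[Si](C)(C)C)C(C)C)C[C@]1(C[C@H]2C(C)(C)OC(=O)[C@@]2(C)C1=O)C(=O)OCC[Si](C)(C)C | intermediate (not isolated)
16 | α-bromo ketone: 14 with bromine on the carbon between C5′ and the ketone (future C6′), both C–Br epimers, other stereocentres as in 14 | C=C(C)[C@@H](C(Br)C(=O)C(C)C)C[C@]1(C[C@H]2C(C)(C)OC(=O)[C@@]2(C)C1=O)C(=O)OCC[Si](C)(C)C | intermediate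
17 | tetrabutylammonium carboxylate formed from 16 by loss of the 2-(trimethylsilyl)ethyl group | C=C(C)[C@@H](C(Br)C(=O)C(C)C)C[C@]1(C[C@H]2C(C)(C)OC(=O)[C@@]2(C)C1=O)C(=O)[O-].CCCC[N+](CCCC)(CCCC)CCCC | intermediate (not isolated)
18 | spiro δ-lactone with the target skeleton, C3′ (R), C5′ (S), mixture of C6′ epimers | C=C(C)[C@@H]1C[C@]2(C[C@H]3C(C)(C)OC(=O)[C@@]3(C)C2=O)C(=O)OC1C(=O)C(C)C | intermediate
19 | exocyclic trimethylsilyl enol ether of 18, C6′=C(OSiMe3)CH(CH3)2 | C=C(C)[C@@H]1C[C@]2(C[C@H]3C(C)(C)OC(=O)[C@@]3(C)C2=O)C(=O)OC1=C(O[Si](C)(C)C)C(C)C | intermediate (not isolated)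
20 | target CNP0216954.2: δ-lactone O1′–C2′(=O)–C3′–C4′H2–C5′H(isopropenyl)–C6′H(isobutyryl) spiro-fused at C3′ to C5 of the (3aR,6aR)-3,3,6a-trimethylcyclopenta[c]furan-1,6-dione core; C3′ (R), C5′ (S), C6′ (S); isopropenyl and isobutyryl cis; δ-lactone carbonyl on the face of the 6a-methyl group | C=C(C)[C@@H]1C[C@]2(C[C@H]3C(C)(C)OC(=O)[C@@]3(C)C2=O)C(=O)O[C@@H]1C(=O)C(C)C | target

Total step count: 10. Longest linear sequence: 10 steps (1 → 20); compounds 11 and 13 are commercial.

Steps most likely to fail

Step 9. The displacement at the β-branched C6′ may be slower than fluoride-induced loss of HBr from the bromo ketone or loss of CO2 from the keto carboxylate. The fallback sets out from 14 and comes back at 18. The ester of 14 is cleaved first with Bu4NF in THF to give the keto acid F1, which is used directly. The O1′–C6′ bond is then made by oxidative C–H lactonisation under iodide/hydroperoxide (hypoiodite) catalysis (Bu4NI 10 mol %, t-BuOOH, EtOAc, rt). In this known α-acyloxylation of ketones the enol is activated by electrophilic iodine and captured by the tethered carboxyl group through a far better leaving group than bromide. Ring size restricts the reaction to C6′, and the enol should be much more reactive toward the oxidant than the isopropenyl group.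

Step 10. Enolisation may take place toward the isopropyl side, or the proton may be delivered with poor facial discrimination. The fallback sets out from 18 and comes back at 20. Catalytic DBU in CH2Cl2 equilibrates the two C6′ epimers, 20 is separated by chromatography on neutral silica, and the recovered 6′-epimer is resubmitted. This thermodynamic approach makes no new compound, none F0.

Step 5. Facial selectivity in the carboxylation may be poor, because CO2 is a small electrophile and the angular 6a-methyl group sits on the convex face. The fallback sets out from 7 and comes back at 10. The order of bond formation is reversed and a chiral catalyst decides the face. Ketone 7 is C-acylated (NaH, dimethyl carbonate, THF, reflux) to the methyl keto ester F2. This is transesterified (Me3SiCH2CH2OH, DMAP, toluene, 100 °C) to the 2-(trimethylsilyl)ethyl keto ester F3. F3 is then allylated by Pd-catalysed asymmetric allylic alkylation ([Pd(C3H5)Cl]2, chiral N,N′-bis[2-(diphenylphosphino)benzoyl]-1,2-diaminocyclohexane ligand, allyl acetate, Cs2CO3, toluene, 0 °C). The ligand enantiomer is chosen to place allyl on the lactone-side face against the substrate bias.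

Further compounds
F1 | step 9 | (3aR,5R,6aR)-3,3,6a-trimethyl-5-[(2R)-5-methyl-4-oxo-2-(prop-1-en-2-yl)hexyl]-1,6-dioxohexahydro-1H-cyclopenta[c]furan-5-carboxylic acid | C=C(C)[C@@H](CC(=O)C(C)C)C[C@]1(C[C@H]2C(C)(C)OC(=O)[C@@]2(C)C1=O)C(=O)O
F0 | step 10 | none | none
F2 | step 5 | methyl (3aR,6aR)-3,3,6a-trimethyl-1,6-dioxohexahydro-1H-cyclopenta[c]furan-5-carboxylate (C5 epimers) | COC(=O)C1C[C@H]2C(C)(C)OC(=O)[C@@]2(C)C1=O
F3 | step 5 | 2-(trimethylsilyl)ethyl (3aR,6aR)-3,3,6a-trimethyl-1,6-dioxohexahydro-1H-cyclopenta[c]furan-5-carboxylate (C5 epimers) | C[Si](C)(C)CCOC(=O)C1C[C@H]2C(C)(C)OC(=O)[C@@]2(C)C1=O
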